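The readings stem from a simulated flask from invented constants; noise was put on by code.

Weigh how J divides between Z and L before you choose a feed.

| flask | L | J | Z | D | remark | time |
|---|---|---|---|---|---|---|
| gamma | 0.056 M | 1.2 equiv | 1 equiv | 0.12 mol% | run made earlier |  |
| zeta | 0.038 M | 1.2 equiv | 1 equiv | 0.12 mol% | run made earlier |  |
| eta | 0.084 M | 1.2 equiv | 1 equiv | 0.12 mol% | run made earlier |  |
| theta | 0.056 M | 1.8 equiv | 1 equiv | 0.12 mol% | run made earlier |  |
| elm | 0.056 M (fed, over 8.0 d) | 1.20 equiv | 1.00 equiv | 0.12 mol% | all else is in the flask from the start; the feed brings no volume worth counting | 12 d |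
| cedar | 0.056 M | 1.20 equiv | 1.00 equiv | 0.12 mol% | everything together at the start | 12 d |
| alder | 0.056 M | 1.20 equiv | 1.00 equiv (fed, over 8.0 d) | 0.12 mol% | all else is in the flask from the start; the feed brings no volume worth counting | 12 d |

- gamma (time / d: E / %, L / %): 0.625: 12.6, 51.9; 1.25: 16.2, 46.2; 3.00: 21.4, 42.7; 8.00: 27.1, 41.9
- zeta (time / d: E / %, L / %): 2.50: 15.5, 48.1; 5.00: 20.7, 45.1; 8.00: 24.5, 43.5; 10.0: 23.3, 42.3
- eta (time / d: E / %, L / %): 2.50: 26.7, 41.6; 5.00: 27.5, 40.9; 8.00: 27.3, 40.0; 10.0: 27.8, 40.2
- theta (time / d: E / %, L / %): 1.25: 26.5, 40.5; 3.00: 40.5, 33.0; 6.00: 51.9, 26.2; 10.0: 60.9, 22.5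

(readings scatter by 0.5 percentage points)

- the earlier runs were read with a standard deviation of 0.5 percentage points

1. the flask with the highest amount of E, in percent of the L charged ("all alike" if they lie within 1.5 percentage points) (elm / cedar / alder / all alike)
2. final E, as a percentage of the L charged, in elm
3. final E, as a percentage of the L charged, in cedar
4. final E, as a percentage of the L charged, in alder

I read the ladder from the fastest rung down. In gamma the missing part of L, set against the L still seen, stood at 0.814 after 1.25 d and 0.740 after 8.00 d. So I treated L and its missing part as one pool, w, the fraction of the charge not yet E.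

On the next rung, gamma had 59.8 % of its 8.00 d E by 1.25 d, sooner than the 8.0 d feed. E then stalled, at 27.1 % in gamma and 27.8 % in eta, while theta, with 1.8 equiv of J, reached 60.9 %. I therefore took J as the limiting reagent, spent in gamma on E and on Z, which left z, the remaining fraction of Z, at 7.10 %.

Z and the pool meet the same J and D, so these cancel from the ratio of their rates, and, taking the split of the pool between L and its missing part as steady, integrating that ratio gives ln z = S ln w. Gamma gives S = 8.37, the selectivity factor: how many times faster Z takes J than the pool does at equal fractions. While that split holds, E receives the share w/(w + S z) of the J being spent.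

The forecast gave elm 15 % (6 % to 27 %), cedar 27.5 % (26 % to 29.5 %) and alder 42 % (22 % to 70 %), reasoning that “Feeding Z keeps the sink low and spares J, so alder should be highest”.

The simulation gave alder 55.7 %, cedar 27.1 % and elm 17.7 %, from this scheme:

    Z + J + D → D + Q (k = 23400 M⁻² h⁻¹)
    L + J + D → D + E (k = 4520 M⁻² h⁻¹)
    L ⇌ G (K = 0.775, k = 0.0685 h⁻¹)

At 8.00 d, when its feed ended, alder held 55.4 % E and 38.5 % of its Z, which fell to 35.8 % by 12.0 d. Across that unfed window, ln z = S ln w gives 55.8 % E, against 55.7 %. In elm, Z fell from 1.52 % to 0.978 % over the same window, starting from 13.6 % E, and the rule gives 18.0 %, against 17.7 %.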